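**Assumptions (one line each)**
- The SMILES is taken literally as the target: it encodes (1R,3S,3aS,6R,6aS), in which the two ring-fusion hydrogens (C3a–H, C6a–H) are trans, the C3 aryl is cis to C4 and the C6 aryl is cis to C1. This is not the cis-fused arrangement usually drawn for pinoresinol lignans (that would need C3a and C6 inverted), and the route is built for exactly the stereoisomer written.
- Vanillin and methyl 4-hydroxybut-2-ynoate are taken as commercial.

Numbering in names: furo[3,4-c]furan, C1 (lactol carbon), O2, C3 (ArCH), C3a, C4 (CH2), O5, C6 (ArCH), C6a. "Ar" = 3-methoxy-4-(triisopropylsilyloxy)phenyl.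

**Retrosynthetic overview**
1. Target ⇐ trans-fused furofuranone by lactone half-reduction (C1) and final phenol desilylation.
2. Ring B (C4–O5 bond, formed second) ⇐ monocyclic lactone 1,4-diol by intramolecular SN2 at the primary carbon, with retention at C6.
3. C6a–C6 bond ⇐ anti-aldol of a cis-4,5-disubstituted γ-butyrolactone with protected vanillin (sets C6a and C6).
4. cis-Lactone (C3, C3a) ⇐ racemic γ-aryl butenolide by the proposed dynamic kinetic Cu–H conjugate reduction.
5. Butenolide (ring A, formed first) ⇐ (Z)-β-iodoenoate from methyl 4-hydroxybut-2-ynoate plus protected vanillin.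

**Route**

Step 1
Reactants: 1 vanillin
Product: 2 3-methoxy-4-(triisopropylsilyloxy)benzaldehyde
Conditions: TIPSCl, imidazole, DMF, rt
Reagents that add atoms: triisopropylsilyl chloride, CC(C)[Si](Cl)(C(C)C)C(C)C
Why: Phenol silylation (silyl ether protection); the aryl TIPS ether tolerates the Grignard, Cu–H/alkoxide, boron enolate, triflation and DIBAL steps.

Step 2
Reactants: 3 methyl 4-hydroxybut-2-ynoate
Product: 4 methyl (Z)-4-hydroxy-3-iodobut-2-enoate
Conditions: NaI, AcOH, 70 °C
Reagents that add atoms: sodium iodide, [Na+].[I-]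
Why: Conjugate hydroiodination of a 2-ynoate; iodide adds at C3 and anti protonation gives the Z isomer (I cis to CO2Me), with CH2OH trans to the ester so it cannot lactonise.

Step 3
Reactants: 4 methyl (Z)-4-hydroxy-3-iodobut-2-enoate
Product: 5 methyl (Z)-3-iodo-4-(triethylsilyloxy)but-2-enoate
Conditions: TESCl, imidazole, CH2Cl2, 0 °C
Reagents that add atoms: chlorotriethylsilane, CC[Si](Cl)(CC)CC
Why: Silyl protection of the primary alcohol; TES is chosen because it can later be removed with buffered HF in the presence of aryl-OTIPS.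

Step 4
Reactants: 5 methyl (Z)-3-iodo-4-(triethylsilyloxy)but-2-enoate; 2 3-methoxy-4-(triisopropylsilyloxy)benzaldehyde
Product: 6 rac-5-Ar-4-[(triethylsilyloxy)methyl]furan-2(5H)-one
Conditions: i-PrMgCl·LiCl, THF, −40 °C; then 2, −40 °C → rt
Reagents that add atoms: none
Why: Iodine–magnesium exchange gives the configurationally stable (Z)-β-magnesio enoate (Knochel-type), which adds 1,2 to the aldehyde; the alkoxide, cis to the ester, lactonises with loss of MeOH (butenolide annulation), giving racemic C5.

Step 5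
Reactants: 6 rac-5-Ar-4-[(triethylsilyloxy)methyl]furan-2(5H)-one
Product: 7 (4S,5S)-5-Ar-4-[(triethylsilyloxy)methyl]dihydrofuran-2(3H)-one (4,5-cis)
Conditions: Cu(OAc)2 (5 mol %), (S)-DTBM-SEGPHOS (5.5 mol %), PMHS, NaOt-Bu (20 mol %), t-BuOH (3 equiv), degassed toluene, 0 °C
Reagents that add atoms: none
Why: Proposed new method: dynamic kinetic asymmetric Cu–H conjugate reduction of a racemic γ-aryl butenolide. The C5–H of 6 is benzylic and vinylogously α to the lactone carbonyl, so catalytic t-BuONa racemises 6 through the achiral 2-oxidofuran faster than reduction; L*Cu–H delivers hydride to C4 of the matched (5R) enantiomer on the face anti to the aryl group (catalyst and substrate control reinforce, the mismatched enantiomer is recycled); t-BuOH protonates the copper enolate and the silane regenerates Cu–H; 7 has no acidic stereocentre, so C5 (S) and C4 (S, CH2OTES cis to aryl) are locked. Closest known reaction type: Cu–H/chiral bisphosphine asymmetric conjugate reduction of β-substituted butenolides and the DKR conjugate reduction of α′-stereogenic cyclopentenones. The ligand antipode (written as S) is not predicted with confidence and must be confirmed on the first run.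

Step 6
Reactants: 7 (4S,5S)-5-Ar-4-[(triethylsilyloxy)methyl]dihydrofuran-2(3H)-one; 2 3-methoxy-4-(triisopropylsilyloxy)benzaldehyde
Product: 8 (3S,4S,5S)-3-[(R)-hydroxy(Ar)methyl]-5-Ar-4-[(triethylsilyloxy)methyl]dihydrofuran-2(3H)-one
Conditions: c-Hex2BOTf, Et3N, CH2Cl2, −78 °C; then 2, −78 → −20 °C; pH 7 buffer, H2O2, MeOH, 0 °C
Reagents that add atoms: none
Why: Boron-mediated anti-aldol (Zimmerman–Traxler); the ring-locked E(O)-enolate gives the anti adduct (carbinol R), and the aldehyde adds to the lactone face opposite the cis C4/C5 substituents (C3 S, 3,4-trans).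

Step 7
Reactants: 8 (3S,4S,5S)-3-[(R)-hydroxy(Ar)methyl]-5-Ar-4-[(triethylsilyloxy)methyl]dihydrofuran-2(3H)-one
Product: 9 (3S,4S,5S)-3-[(R)-hydroxy(Ar)methyl]-4-(hydroxymethyl)-5-Ar-dihydrofuran-2(3H)-one
Conditions: HF·pyridine, pyridine, THF, 0 °C
Reagents that add atoms: none
Why: Selective acidic-fluoride cleavage of the primary alkyl TES ether; aryl TIPS ethers survive, and with no base present the β-hydroxy lactone cannot undergo retro-aldol or C3 epimerisation.

Step 8
Reactants: 9 (3S,4S,5S)-3-[(R)-hydroxy(Ar)methyl]-4-(hydroxymethyl)-5-Ar-dihydrofuran-2(3H)-one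
Product: 10 (3S,3aS,6R,6aS)-3,6-bis-Ar-tetrahydro-1H,3H-furo[3,4-c]furan-1-one (trans ring fusion)
Conditions: Tf2O (1.05 equiv), 2,6-di-tert-butyl-4-methylpyridine, CH2Cl2, −78 → 0 °C
Reagents that add atoms: none
Why: Intramolecular Williamson-type etherification through the in situ primary triflate (5-exo-tet SN2); the C–O bond forms at the primary carbon so C6 keeps its configuration, the irreversible displacement pays for the strain of the trans fusion, and the hindered base cannot enolise C6a.

Step 9
Reactants: 10 (3S,3aS,6R,6aS)-3,6-bis-Ar-tetrahydro-1H,3H-furo[3,4-c]furan-1-one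
Product: 11 (1R,3S,3aS,6R,6aS)-3,6-bis-Ar-tetrahydro-1H,3H-furo[3,4-c]furan-1-ol
Conditions: DIBAL-H (1.1 equiv), CH2Cl2, −78 °C; MeOH then aq. Rochelle salt
Reagents that add atoms: none
Why: Half-reduction of a lactone to the lactol with DIBAL-H; C1 is set by anomeric equilibration, which should favour the (1R) anomer with OH trans to the C6a–C6 bond, and the cold neutral work-up limits ring-opening and C6a epimerisation.

Step 10
Reactants: 11 (1R,3S,3aS,6R,6aS)-3,6-bis-Ar-tetrahydro-1H,3H-furo[3,4-c]furan-1-ol
Product: 12 (1R,3S,3aS,6R,6aS)-3,6-bis(4-hydroxy-3-methoxyphenyl)tetrahydro-1H,3H-furo[3,4-c]furan-1-ol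
Conditions: TBAF, AcOH (1:1), THF, 0 °C
Reagents that add atoms: none
Why: Fluoride desilylation of the two aryl TIPS ethers; AcOH buffering keeps the medium near neutral so the lactol and the benzylic ethers are untouched.

**Compound list**
1 | vanillin | COc1cc(C=O)ccc1O | starting material
2 | 3-methoxy-4-(triisopropylsilyloxy)benzaldehyde | COc1cc(C=O)ccc1O[Si](C(C)C)(C(C)C)C(C)C | intermediate
3 | methyl 4-hydroxybut-2-ynoate | COC(=O)C#CCO | starting material
4 | methyl (Z)-4-hydroxy-3-iodobut-2-enoate | COC(=O)/C=C(\I)CO | intermediate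
5 | methyl (Z)-3-iodo-4-(triethylsilyloxy)but-2-enoate | COC(=O)/C=C(\I)CO[Si](CC)(CC)CC | intermediate
6 | rac-5-Ar-4-[(triethylsilyloxy)methyl]furan-2(5H)-one (racemic) | COc1cc(C2OC(=O)C=C2CO[Si](CC)(CC)CC)ccc1O[Si](C(C)C)(C(C)C)C(C)C | intermediate
7 | (4S,5S)-5-Ar-4-[(triethylsilyloxy)methyl]dihydrofuran-2(3H)-one | COc1cc([C@H]2OC(=O)C[C@H]2CO[Si](CC)(CC)CC)ccc1O[Si](C(C)C)(C(C)C)C(C)C | intermediate
8 | (3S,4S,5S)-3-[(R)-hydroxy(Ar)methyl]-5-Ar-4-[(triethylsilyloxy)methyl]dihydrofuran-2(3H)-one | COc1cc([C@H]2OC(=O)[C@H]([C@@H](O)c3ccc(O[Si](C(C)C)(C(C)C)C(C)C)c(OC)c3)[C@H]2CO[Si](CC)(CC)CC)ccc1O[Si](C(C)C)(C(C)C)C(C)C | intermediate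
9 | (3S,4S,5S)-3-[(R)-hydroxy(Ar)methyl]-4-(hydroxymethyl)-5-Ar-dihydrofuran-2(3H)-one | COc1cc([C@H]2OC(=O)[C@H]([C@@H](O)c3ccc(O[Si](C(C)C)(C(C)C)C(C)C)c(OC)c3)[C@H]2CO)ccc1O[Si](C(C)C)(C(C)C)C(C)C | intermediate
10 | (3S,3aS,6R,6aS)-3,6-bis-Ar-tetrahydro-1H,3H-furo[3,4-c]furan-1-one | COc1cc([C@H]2OC(=O)[C@H]3[C@H]2CO[C@H]3c2ccc(O[Si](C(C)C)(C(C)C)C(C)C)c(OC)c2)ccc1O[Si](C(C)C)(C(C)C)C(C)C | intermediate
11 | (1R,3S,3aS,6R,6aS)-3,6-bis-Ar-tetrahydro-1H,3H-furo[3,4-c]furan-1-ol | COc1cc([C@H]2O[C@@H](O)[C@H]3[C@H]2CO[C@H]3c2ccc(O[Si](C(C)C)(C(C)C)C(C)C)c(OC)c2)ccc1O[Si](C(C)C)(C(C)C)C(C)C | intermediate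
12 | (1R,3S,3aS,6R,6aS)-3,6-bis(4-hydroxy-3-methoxyphenyl)tetrahydro-1H,3H-furo[3,4-c]furan-1-ol | COc1cc([C@H]2O[C@@H](O)[C@H]3[C@H]2CO[C@H]3c2ccc(O)c(OC)c2)ccc1O | target

**Totals**
- Total steps: 10
- Longest linear sequence: 9 steps (3 → 4 → 5 → 6 → 7 → 8 → 9 → 10 → 11 → 12)

**Three steps most likely to fail**
1. Step 5 (proposed DKR Cu–H reduction): racemisation may be too slow or ee/dr too low. Fallback (known chemistry, auxiliary control): Mg-catalysed Evans anti-aldol of N-(pent-4-enoyl)-4-benzyloxazolidinone with 2, then LiBH4 auxiliary removal, TES protection of the primary alcohol, ozonolysis and lactol oxidation (TEMPO/PhI(OAc)2) to reach 7. The anti adduct maps onto the 4,5-cis lactone.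
2. Step 8 (closing the strained trans-fused THF by SN2): lactone-carbonyl participation or elimination may compete. Fallback: swap the order of ring closures. Open the lactone of 8 as its Weinreb amide with the C5–OH silylated, close ring B as an unstrained monocyclic THF by the same primary-triflate etherification, then re-form the lactone last by intramolecular acyl substitution, so the trans fusion is made by lactonisation.
3. Step 9 (and the lactol's survival through step 10): the trans-fused lactol may ring-open to the hydroxy-aldehyde, over-reduce, or epimerise at C6a. Fallback: change to a trapped-lactol endgame. Run DIBAL-H with in situ Ac2O/pyridine/DMAP (reductive acetylation) to hold the closed form as the C1 acetate, remove the aryl silyl groups, and release the lactol last under neutral enzymatic (lipase) hydrolysis.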